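## Structural features

The target, (4R,5R,6R,7S,8S,9R,10R), is a ten-membered carbocycle (C1–C10) trans-fused across C7–C8 to an α-methylene γ-lactone (C11, C12, exocyclic C13, lactone oxygen on C8). One arc of the ring, C4 to C10, carries seven contiguous stereocentres: the trans-4,5-epoxide with its C4 methyl group, the tigloyloxy carbon C6, the fusion carbons C7 and C8, the free carbinol C9 and the methyl-bearing C10. The other arc, C1–C3, is three plain methylene groups. The fragile groups are the methylene lactone (a Michael acceptor that also reacts with metathesis catalysts and diimide), the trisubstituted epoxide (acid, and transannular attack by O9), the tiglate (enolate chemistry) and the three neighbouring oxygens on C6, C8 and C9, between which the lactone carbonyl or an acyl group can migrate once an alkoxide is formed. The real difficulty is twofold: closing a strained medium ring, and setting a dense stereo-array that cannot be trusted to follow from medium-ring conformations. The key step exploits the stereocentre-free arc: the C1–C2 bond has no function in the target, so it can be made as an alkene from a vinyl group on C10 and an allyl group on C4 and then saturated, which lets every stereocentre be installed beforehand on an open chain.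

## Logic of the disconnections

29 ⇐ 28 ⇐ 27 ⇐ 26. Going backwards, O9 is re-silylated (28), the ester C–O bond at O6 is cut (27) and O6 is re-silylated (26). The ester is cut this late because an α,β-unsaturated ester would not survive the enolate chemistry at C11, and O9 must stay masked while O6 is acylated. The gain is that 26 carries only two robust silyl ethers of different size. The forward demand is a clean size-based discrimination between them, and acylation and desilylation conditions that never form an alkoxide next to the lactone, the epoxide or the enoate.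

26 ⇐ 22. The C11=C13 double bond is cut and C13 removed. The methylene lactone would engage a metathesis catalyst, be reduced by diimide and accept nucleophiles, so it must come after ring closure and alkene reduction. The gain is a plain lactone. The demand is kinetic enolisation at C11 beside an epoxide and two silyl ethers, and an elimination that gives only the exocyclic alkene.

22 ⇐ 21 ⇐ 20. A C1=C2 double bond is reintroduced (21) and then cut, each terminus gaining one carbon (20). This bond lies in the only part of the ring without stereocentres or functionality. The gain is the largest of the route: the ten-membered ring is replaced by a five-membered lactone carrying two side chains. The demand is cyclisation in preference to oligomerisation, and a reduction that spares the epoxide.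

20 ⇐ 19 ⇐ 18. The O6–Si bond and then both C–O bonds of the epoxide are cut, leaving an (E)-C4=C5 alkene beside the free C6 carbinol in 18. The carbinol can direct oxygen delivery, and the (E)-geometry maps onto the trans-epoxide. Two stereocentres are traded for one alkene geometry. The demand is reagent control strong enough to give the erythro (5,6-anti) isomer against the allylic strain from the C4 methyl group cis to C6.

18 ⇐ 12 + 15. The C5–C6 bond is cut between an aldehyde carbon and an alkenyl carbon. This is the convergent point and divides the molecule into a stereo-rich lactone and a simple diene. The demand is a nucleophile that is not basic, because C7 is α to the aldehyde and β to the lactone oxygen, and that adds to the face set by C7.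

15 ⇐ 13. The C4–CH3 bond and the C5–I bond are cut, which is a syn addition across a terminal alkyne in the forward sense. The demand is regio- and syn-selective carbometalation and replacement of the metal with retention.

12 ⇐ 10 ⇐ 9 ⇐ 6 + 7. The C6 aldehyde is masked as a cyclic acetal (10), the O9–Si bond is cut (9), and then the C9–C10 bond is cut. One bond formation brings in C10, its methyl group, the C9 carbinol and the vinyl group needed for ring closure. The demand is a closed transition state that turns (E)-geometry into the anti pair, and facial selection at C9 by the oxygenated C8 centre.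

6 ⇐ 5 ⇐ 4 ⇐ 2 + 3, and 2 ⇐ 1. The C9 aldehyde is returned to the alcohol (5) and its silyl ether (4), and then the C6–C7 bond is cut, C6 arriving as an acetal carbon. C8 comes from the chiral pool and directs C7. The demand is addition trans to the C8 substituent under conditions that do not enolise the butenolide.

## Other disconnections considered

Alternative 1: The ring is traced through two bonds, C4–C5 and C1–C10, to a [2+2] photocycloaddition between the six-membered enone A1 and 1-methylcyclobutene A2. Irradiation would give the cis-anti-cis tricycle A3, and heating would open its bicyclo[2.2.0]hexane unit (cleavage of C5–C10 and C1–C4) to the cyclodeca-1(10),4-dienone A4.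
- In its favour: no macrocyclisation is involved, so dilution, catalyst loading and oligomerisation are not issues. On the ring-forming event itself this plan is the better one. Two skeletal bonds come in one step from a terpene-derived enone, and the (E)-C4=C5 alkene appears where the epoxide must go.
- Against it here: the four stereocentres created in A3 are all destroyed, the orientation of the unsymmetrical cyclobutene on the enone is not assured, and A4 could equilibrate by Cope rearrangement with a divinylcyclohexane.
- A4 is also far from the target in oxidation pattern. C8 is a bare methylene, C9 a ketone, C1=C10 must be reduced selectively beside C4=C5 to create C10, and one methyl of the C7 silyloxy-isopropyl group must become the lactone carbonyl.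
- Comparison on structure: five stereocentres (C4, C5, C8, C9, C10) would have to be set on the flexible ring under conformational control, whereas the chosen plan sets all seven on an open chain under reagent control.
- Comparison on mechanism: a triplet diradical cycloaddition and a thermal fragmentation stand against a catalytic metathesis. Both are established reaction types and neither is intrinsically more reliable, so this point is equal.
- Comparison on step economy: the alternative would reach a ten-membered ring in fewer steps, but the corrections after ring formation would probably outnumber the five steps that follow ring closure in the chosen route.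

Alternative 2: C6–C7 is the bond made and C4–C9 the bond broken. The potassium alkoxide of the trans-1,2-dialkenylcyclohexanol A5 (KH, 18-crown-6, THF) would undergo an anionic oxy-Cope rearrangement through a chair to the enolate of the (E)-cyclodecenone A6.
- In its favour: enolate formation drives the ring expansion and no dilution is needed. The chair should transfer the two (E)-alkenes of A5 into the syn C6/C7 relationship and the (E)-C4=C5 alkene, so the step creates two stereocentres where the metathesis creates none. On that count it is the better step. C10 is already present, and the enolate could in principle be oxidised in the same flask to introduce O8.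
- Against it here: A5 is itself demanding. It needs, in enantiopure form, a quaternary carbon bearing an enol ether next to a tertiary carbinol, with the two alkenyl groups trans.
- After the key step, O8, the C9 carbinol, the epoxide and the oxidation of the isopropenyl methyl group to the lactone carbonyl all remain. C10, α to the C9 ketone, could epimerise, and KH tolerates fewer functional groups than a ruthenium carbene.
- Comparison on structure: three of the seven stereocentres (C6, C7, C10) would be present at the key step and four would be added on the ring, against seven of seven before ring closure in the chosen plan.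
- Comparison on mechanism: the stereochemical course of a concerted sigmatropic shift is at least as predictable as anything in the chosen key step, so this point is equal or better.
- Comparison on step economy: the step count to the ring would be similar and the count after it higher.

Alternative 3: C7–C8 is made while the O–C13 bond is broken. The thirteen-membered α-allyloxy ketone A7 would be deprotonated at C8 with LiN(SiMe3)2, and the enolate would attack C7 in a [2,3]-Wittig rearrangement, contracting the ether to the ten-membered hydroxy ketone A8.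
- In its favour: the hard medium-ring closure is replaced by closure of an unstrained thirteen-membered ether. On ease of ring closure this is the better plan. The step creates C7 and C8 together, frees the C8 hydroxyl that becomes the lactone oxygen, and forms the isopropenyl group that becomes C11–C13. A8 has oxygen on C6, C8 and C9, an oxygenation pattern equal to that of the chosen plan at the same stage.
- Against it here: the C7/C8 relationship would depend on enolate geometry and on the folding of the macrocycle in a five-membered transition state, which is hard to predict. A [1,2]-shift and enolate equilibration towards C10 could compete.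
- Afterwards the C9 ketone must be reduced to the correct carbinol, the isopropenyl methyl group oxidised and lactonised, and C4=C5 epoxidised on the correct face, all under conformational control.
- Comparison on structure: four stereocentres (C6, C7, C8, C10) would be in place after the key step, against seven before it in the chosen plan.
- Comparison on mechanism: a strongly basic rearrangement with two competing pathways stands against a neutral catalytic ring closure whose only selectivity issue is cyclisation versus oligomerisation.
- Comparison on step economy: the macrocyclic ether needs its own multistep assembly, and the steps after contraction would again exceed those after metathesis.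

Key step: step 12

Remark on the chemistry: the C1=C2 alkene of 21 is written as the Z isomer; the E isomer or a mixture serves equally because step 13 removes it. The configurations at C11 in 24 and 25 and at the N,O-acetal carbon of 11 are left open because these centres are transient.

## Steps

Step 1
Reactants: 1 (S)-5-(hydroxymethyl)furan-2(5H)-one
Product: 2 (S)-5-{[(tert-butyldimethylsilyl)oxy]methyl}furan-2(5H)-one
Conditions: TBSCl, imidazole, CH2Cl2, 0 °C → rt
Reagents that add atoms: tert-butyldimethylsilyl chloride, CC(C)(C)[Si](C)(C)Cl
Why: Silylation of a primary alcohol with a weak base, which does not enolise the butenolide, so the C8 configuration is kept; the bulky silyl ether later shields one face of the enoate.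

Step 2
Reactants: 2 (S)-5-{[(tert-butyldimethylsilyl)oxy]methyl}furan-2(5H)-one; 3 1,3-dioxolane
Product: 4 (4S,5S)-5-{[(tert-butyldimethylsilyl)oxy]methyl}-4-(1,3-dioxolan-2-yl)oxolan-2-one
Conditions: Ph2CO (10 mol %), 1,3-dioxolane as solvent, hν (350 nm), degassed, rt
Reagents that add atoms: none
Why: Photosensitised radical conjugate addition (Giese type): triplet benzophenone abstracts the acetal hydrogen and the nucleophilic dioxolan-2-yl radical adds to the β-carbon on the face opposite the silyloxymethyl group, which sets C7 trans to C8; the acetal is the masked C6 aldehyde.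

Step 3
Reactants: 4 (4S,5S)-5-{[(tert-butyldimethylsilyl)oxy]methyl}-4-(1,3-dioxolan-2-yl)oxolan-2-one
Product: 5 (4S,5S)-4-(1,3-dioxolan-2-yl)-5-(hydroxymethyl)oxolan-2-one
Conditions: Bu4NF, AcOH, THF, 0 °C → rt
Reagents that add atoms: none
Why: Fluoride-driven desilylation; acetic acid buffers the alkoxide so that the lactone neither opens nor migrates, and the acetal is inert to fluoride.

Step 4
Reactants: 5 (4S,5S)-4-(1,3-dioxolan-2-yl)-5-(hydroxymethyl)oxolan-2-one
Product: 6 (2S,3S)-3-(1,3-dioxolan-2-yl)-5-oxooxolane-2-carbaldehyde
Conditions: Dess–Martin periodinane, CH2Cl2, 0 °C → rt; used crude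
Reagents that add atoms: none
Why: Dess–Martin oxidation without amine base, so the α-acyloxy aldehyde should not epimerise at C8; it is taken on at once because such aldehydes hydrate and epimerise on standing.

Step 5
Reactants: 6 (2S,3S)-3-(1,3-dioxolan-2-yl)-5-oxooxolane-2-carbaldehyde; 7 (E)-crotylboronic acid pinacol ester
Product: 9 (4S,5S)-4-(1,3-dioxolan-2-yl)-5-[(1R,2R)-1-hydroxy-2-methylbut-3-en-1-yl]oxolan-2-one, via pinacol borate ester 8 (not isolated)
Conditions: 7 (1.5 equiv), toluene, 4 Å MS, rt; aq. NaHCO3 work-up
Reagents that add atoms: none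
Why: Uncatalysed crotylboration through a closed six-membered chair, so the (E)-geometry of 7 becomes the C9/C10 anti relationship; the aldehyde face is chosen by the polar Felkin–Anh (Cornforth) preference of the oxygenated C8 centre, attack anti to the C8–O bond giving the 8,9-anti isomer; hydrolysis of 8 on work-up frees the alcohol.

Step 6
Reactants: 9 (4S,5S)-4-(1,3-dioxolan-2-yl)-5-[(1R,2R)-1-hydroxy-2-methylbut-3-en-1-yl]oxolan-2-one
Product: 10 (4S,5S)-5-[(1R,2R)-1-{[tert-butyldimethylsilyl]oxy}-2-methylbut-3-en-1-yl]-4-(1,3-dioxolan-2-yl)oxolan-2-one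
Conditions: TBSOTf, 2,6-lutidine, CH2Cl2, −78 °C
Reagents that add atoms: tert-butyldimethylsilyl trifluoromethanesulfonate, CC(C)(C)[Si](C)(C)OS(=O)(=O)C(F)(F)F
Why: Silyl triflate silylation of a hindered secondary alcohol; at −78 °C with a hindered pyridine the cyclic acetal and the lactone should not be engaged, and capping O9 removes a hydroxyl that could attack the lactone.

Step 7
Reactants: 10 (4S,5S)-5-[(1R,2R)-1-{[tert-butyldimethylsilyl]oxy}-2-methylbut-3-en-1-yl]-4-(1,3-dioxolan-2-yl)oxolan-2-one
Product: 12 (2S,3S)-2-[(1R,2R)-1-{[tert-butyldimethylsilyl]oxy}-2-methylbut-3-en-1-yl]-5-oxooxolane-3-carbaldehyde, via collidinium salt 11 (not isolated)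
Conditions: TESOTf, 2,4,6-collidine, CH2Cl2, 0 °C; then H2O
Reagents that add atoms: water, O
Why: Chemoselective acetal cleavage: the silyl triflate opens the dioxolane to an oxocarbenium ion that collidine traps as salt 11, and water hydrolyses 11 at near-neutral pH; the silyl ether is not touched, and C7 (α to the new aldehyde, β to the lactone oxygen) meets neither protic acid nor strong base.

Step 8
Reactants: 13 pent-1-en-4-yne
Product: 15 (E)-1-iodo-2-methylpenta-1,4-diene, via alkenyldimethylalane 14 (not isolated)
Conditions: AlMe3, Cp2ZrCl2 (20 mol %), CH2Cl2, 0 °C → rt; then I2, THF, −30 → 0 °C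
Reagents that add atoms: trimethylaluminium, C[Al](C)C; iodine, II
Why: Zirconium-catalysed carboalumination (Negishi) adds methyl and aluminium syn across the terminal alkyne with aluminium at the terminus, and iodine replaces aluminium with retention, which fixes the (E)-trisubstituted alkene; the monosubstituted alkene is not carbometalated under these conditions.

Step 9
Reactants: 12 (2S,3S)-2-[(1R,2R)-1-{[tert-butyldimethylsilyl]oxy}-2-methylbut-3-en-1-yl]-5-oxooxolane-3-carbaldehyde; 15 (E)-1-iodo-2-methylpenta-1,4-diene
Product: 18 (4R,5S)-5-[(1R,2R)-1-{[tert-butyldimethylsilyl]oxy}-2-methylbut-3-en-1-yl]-4-[(1S,2E)-1-hydroxy-3-methylhexa-2,5-dien-1-yl]oxolan-2-one, via alkenylchromium dichloride 16 (not isolated), via chromium alkoxide 17 (not isolated)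
Conditions: CrCl2 (4 equiv), NiCl2 (2 mol %), DMSO, rt; H2O work-up
Reagents that add atoms: none
Why: Nozaki–Hiyama–Kishi coupling: zerovalent nickel inserts into the C–I bond and passes the alkenyl group to trivalent chromium, which adds only to the aldehyde and is too weakly basic to epimerise C7 or expel the lactone oxygen; Felkin–Anh addition anti to the C8 branch should favour the carbinol drawn (6R in the target; S here by priority only), and a C6 epimer would be removed in step 10.

Step 10
Reactants: 18 (4R,5S)-5-[(1R,2R)-1-{[tert-butyldimethylsilyl]oxy}-2-methylbut-3-en-1-yl]-4-[(1S,2E)-1-hydroxy-3-methylhexa-2,5-dien-1-yl]oxolan-2-one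
Product: 19 (4R,5S)-5-[(1R,2R)-1-{[tert-butyldimethylsilyl]oxy}-2-methylbut-3-en-1-yl]-4-{(R)-hydroxy[(2R,3R)-3-methyl-3-(prop-2-en-1-yl)oxiran-2-yl]methyl}oxolan-2-one
Conditions: Ti(OiPr)4 (1.0 equiv), D-(−)-diisopropyl tartrate (1.2 equiv), t-BuOOH, 4 Å MS, CH2Cl2, −20 °C
Reagents that add atoms: tert-butyl hydroperoxide, CC(C)(C)OO
Why: Sharpless asymmetric epoxidation of a secondary allylic alcohol: with the D-tartrate the titanium complex delivers oxygen to the C4=C5 face that is the fast, matched one for this carbinol and gives the erythro (5,6-anti) epoxy alcohol with (4R,5R) configuration; the isolated terminal alkenes are not epoxidised, and a C6-epimeric carbinol would react slowly and be separated here.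

Step 11
Reactants: 19 (4R,5S)-5-[(1R,2R)-1-{[tert-butyldimethylsilyl]oxy}-2-methylbut-3-en-1-yl]-4-{(R)-hydroxy[(2R,3R)-3-methyl-3-(prop-2-en-1-yl)oxiran-2-yl]methyl}oxolan-2-one
Product: 20 (4S,5S)-5-[(1R,2R)-1-{[tert-butyldimethylsilyl]oxy}-2-methylbut-3-en-1-yl]-4-{(R)-[(2R,3R)-3-methyl-3-(prop-2-en-1-yl)oxiran-2-yl][(triethylsilyl)oxy]methyl}oxolan-2-one
Conditions: TESCl, imidazole, CH2Cl2, 0 °C
Reagents that add atoms: chlorotriethylsilane, CC[Si](CC)(CC)Cl
Why: Mild silylation that leaves the epoxide alone; O6 is capped so that it cannot attack the lactone carbonyl and so that it can later be released in the presence of the bulkier O9 silyl ether.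

Step 12
Reactants: 20 (4S,5S)-5-[(1R,2R)-1-{[tert-butyldimethylsilyl]oxy}-2-methylbut-3-en-1-yl]-4-{(R)-[(2R,3R)-3-methyl-3-(prop-2-en-1-yl)oxiran-2-yl][(triethylsilyl)oxy]methyl}oxolan-2-one
Product: 21 (1Z;4R,5R,6R,7S,8S,9R,10R)-4,5-epoxy-4,10-dimethyl-6-(triethylsilyloxy)-9-(tert-butyldimethylsilyloxy)cyclodec-1-ene trans-fused at C7/C8 to a γ-lactone (C11H2; C12=O; O on C8)
Conditions: RuCl2(=CHPh)(PCy3)(H2IMes) (second-generation Grubbs catalyst, 15 mol % in portions), 1,4-benzoquinone (20 mol %), toluene (1 mM), 80 °C, Ar sparge
Reagents that add atoms: none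
Why: Ring-closing olefin metathesis. After phosphine loss the ruthenium benzylidene undergoes [2+2] cycloaddition with the unhindered allyl terminus and cycloreversion places the metal on C2; this alkylidene then meets the C10 vinyl group intramolecularly, and collapse of the second ruthenacyclobutane forms C1=C2 and a ruthenium methylidene, the two lost carbons leaving as ethene. The closest known reaction type is ring-closing metathesis to ten-membered carbocycles and lactones that carry ring or epoxide constraints. The one ring closed is the ten-membered carbocycle C1–C10, closed at an alkene inside the ring from two monosubstituted terminal alkenes. No stereocentre is formed, and the alkene may be Z (as written) or E because step 13 erases it. The selectivity needed is cyclisation over acyclic diene metathesis oligomerisation; millimolar dilution, portionwise catalyst addition and removal of ethene favour it, as does the substrate, in which the trans-lactone at C7/C8 and the trans-epoxide at C4/C5 act as two rigid turns that bring the termini together. There is no third alkene that could close a smaller ring, and 1,4-benzoquinone suppresses ruthenium hydride migration of the terminal alkenes, which would otherwise lead to ring-contracted products.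

Step 13
Reactants: 21 (1Z;4R,5R,6R,7S,8S,9R,10R)-4,5-epoxy-4,10-dimethyl-6-(triethylsilyloxy)-9-(tert-butyldimethylsilyloxy)cyclodec-1-ene trans-fused at C7/C8 to a γ-lactone (C11H2; C12=O; O on C8)
Product: 22 (4R,5R,6R,7S,8S,9R,10R)-4,5-epoxy-4,10-dimethyl-6-(triethylsilyloxy)-9-(tert-butyldimethylsilyloxy)cyclodecane trans-fused at C7/C8 to a γ-lactone (C11H2; C12=O; O on C8)
Conditions: 2-O2NC6H4SO2NHNH2, Et3N, CH2Cl2, rt (repeated charges)
Reagents that add atoms: none
Why: Diimide reduction: diazene formed in the flask transfers two hydrogens suprafacially to the disubstituted ring alkene whatever its geometry; with no metal hydride or hydrogenation catalyst present the epoxide, the lactone and both silyl ethers should be untouched.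

Step 14
Reactants: 22 (4R,5R,6R,7S,8S,9R,10R)-4,5-epoxy-4,10-dimethyl-6-(triethylsilyloxy)-9-(tert-butyldimethylsilyloxy)cyclodecane trans-fused at C7/C8 to a γ-lactone (C11H2; C12=O; O on C8)
Product: 26 (4R,5R,6R,7S,8S,9R,10R)-4,5-epoxy-4,10-dimethyl-6-(triethylsilyloxy)-9-(tert-butyldimethylsilyloxy)cyclodecane trans-fused at C7/C8 to an α-methylene γ-lactone (C11=C13H2; C12=O; O on C8), via lithium enolate 23 (not isolated), via Mannich base 24 (not isolated), via trimethylammonium iodide 25 (not isolated)
Conditions: LiN(iPr)2, THF, −78 °C; Me2N=CH2+ I−, −78 → 0 °C; then MeI, rt; then sat. aq. NaHCO3, rt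
Reagents that add atoms: N,N-dimethylmethyleneiminium iodide (Eschenmoser's salt), C=[N+](C)C.[I-]
Why: α-Methylenation of a lactone: the enolate is aminomethylated by the iminium salt (Mannich reaction), the amine is quaternised, and mild base removes the remaining α-hydrogen with loss of trimethylamine (E1cB), which can only give the exocyclic alkene; the C11 configuration of 24 and 25 is irrelevant.

Step 15
Reactants: 26 (4R,5R,6R,7S,8S,9R,10R)-4,5-epoxy-4,10-dimethyl-6-(triethylsilyloxy)-9-(tert-butyldimethylsilyloxy)cyclodecane trans-fused at C7/C8 to an α-methylene γ-lactone (C11=C13H2; C12=O; O on C8)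
Product: 27 (4R,5R,6R,7R,8S,9R,10R)-4,5-epoxy-6-hydroxy-4,10-dimethyl-9-(tert-butyldimethylsilyloxy)cyclodecane trans-fused at C7/C8 to an α-methylene γ-lactone (C7 descriptor changed by priority only)
Conditions: HF·pyridine, pyridine, THF, 0 °C
Reagents that add atoms: none
Why: Selective desilylation: buffered fluoride should cleave the triethylsilyl ether much faster than the hindered tert-butyldimethylsilyl ether at C9, and the excess pyridine keeps the medium from opening the epoxide.

Step 16
Reactants: 27 (4R,5R,6R,7R,8S,9R,10R)-4,5-epoxy-6-hydroxy-4,10-dimethyl-9-(tert-butyldimethylsilyloxy)cyclodecane trans-fused at C7/C8 to an α-methylene γ-lactone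
Product: 28 (4R,5R,6R,7R,8S,9R,10R)-4,5-epoxy-4,10-dimethyl-6-[(E)-2-methylbut-2-enoyloxy]-9-(tert-butyldimethylsilyloxy)cyclodecane trans-fused at C7/C8 to an α-methylene γ-lactone
Conditions: tigloyl chloride, DMAP, pyridine, CH2Cl2, 0 °C → rt
Reagents that add atoms: (E)-2-methylbut-2-enoyl chloride (tigloyl chloride), C/C=C(\C)C(=O)Cl
Why: DMAP-catalysed acylation through the acylpyridinium ion; the weak base does not form the C6 alkoxide, so migration of the lactone to O6 is not promoted, and the (E)-enoate is the stable geometry of this acyl group.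

Step 17
Reactants: 28 (4R,5R,6R,7R,8S,9R,10R)-4,5-epoxy-4,10-dimethyl-6-[(E)-2-methylbut-2-enoyloxy]-9-(tert-butyldimethylsilyloxy)cyclodecane trans-fused at C7/C8 to an α-methylene γ-lactone
Product: 29 (4R,5R,6R,7S,8S,9R,10R)-4,5-epoxy-9-hydroxy-4,10-dimethyl-6-[(E)-2-methylbut-2-enoyloxy]cyclodecane trans-fused at C7/C8 to an α-methylene γ-lactone (target CNP0165329.2)
Conditions: HF·pyridine, THF, 0 °C → rt
Reagents that add atoms: none
Why: Fluoride-assisted cleavage of the last silyl ether under weakly acidic, non-nucleophilic conditions, chosen over basic fluoride so that no alkoxide forms that could add to the methylene lactone, move the tiglate or open the epoxide.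

## Compound list

1 | (S)-5-(hydroxymethyl)furan-2(5H)-one | OC[C@H]1OC(=O)C=C1 | starting material
2 | (S)-5-{[(tert-butyldimethylsilyl)oxy]methyl}furan-2(5H)-one | CC(C)(C)[Si](C)(C)OC[C@H]1OC(=O)C=C1 | intermediate
3 | 1,3-dioxolane | C1COCO1 | starting material
4 | (4S,5S)-5-{[(tert-butyldimethylsilyl)oxy]methyl}-4-(1,3-dioxolan-2-yl)oxolan-2-one | CC(C)(C)[Si](C)(C)OC[C@H]1OC(=O)C[C@@H]1C2OCCO2 | intermediate
5 | (4S,5S)-4-(1,3-dioxolan-2-yl)-5-(hydroxymethyl)oxolan-2-one | OC[C@H]1OC(=O)C[C@@H]1C2OCCO2 | intermediate
6 | (2S,3S)-3-(1,3-dioxolan-2-yl)-5-oxooxolane-2-carbaldehyde | O=C[C@H]1OC(=O)C[C@@H]1C2OCCO2 | intermediate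
7 | (E)-crotylboronic acid pinacol ester, 2-[(2E)-but-2-en-1-yl]-4,4,5,5-tetramethyl-1,3,2-dioxaborolane | C/C=C/CB1OC(C)(C)C(C)(C)O1 | starting material
8 | pinacol borate ester of 9 (boron on O9) | C=C[C@@H](C)[C@@H](OB2OC(C)(C)C(C)(C)O2)[C@H]1OC(=O)C[C@@H]1C3OCCO3 | intermediate (not isolated)
9 | (4S,5S)-4-(1,3-dioxolan-2-yl)-5-[(1R,2R)-1-hydroxy-2-methylbut-3-en-1-yl]oxolan-2-one | C=C[C@@H](C)[C@@H](O)[C@H]1OC(=O)C[C@@H]1C2OCCO2 | intermediate
10 | (4S,5S)-5-[(1R,2R)-1-{[tert-butyldimethylsilyl]oxy}-2-methylbut-3-en-1-yl]-4-(1,3-dioxolan-2-yl)oxolan-2-one | C=C[C@@H](C)[C@@H](O[Si](C)(C)C(C)(C)C)[C@H]1OC(=O)C[C@@H]1C2OCCO2 | intermediate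
11 | 2,4,6-trimethylpyridinium N,O-acetal triflate from 10 (C6 bearing the pyridinium nitrogen and a 2-(triethylsilyloxy)ethoxy group) | C=C[C@@H](C)[C@@H](O[Si](C)(C)C(C)(C)C)[C@H]1OC(=O)C[C@@H]1C(OCCO[Si](CC)(CC)CC)[n+]2c(C)cc(C)cc2C.[O-]S(=O)(=O)C(F)(F)F | intermediate (not isolated)
12 | (2S,3S)-2-[(1R,2R)-1-{[tert-butyldimethylsilyl]oxy}-2-methylbut-3-en-1-yl]-5-oxooxolane-3-carbaldehyde | C=C[C@@H](C)[C@@H](O[Si](C)(C)C(C)(C)C)[C@H]1OC(=O)C[C@@H]1C=O | intermediate
13 | pent-1-en-4-yne | C=CCC#C | starting material
14 | dimethyl[(E)-2-methylpenta-1,4-dien-1-yl]alumane | C=CC/C(C)=C/[Al](C)C | intermediate (not isolated)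
15 | (E)-1-iodo-2-methylpenta-1,4-diene | C=CC/C(C)=C/I | intermediate
16 | [(E)-2-methylpenta-1,4-dien-1-yl]chromium dichloride | C=CC/C(C)=C/[Cr](Cl)Cl | intermediate (not isolated)
17 | dichlorochromium alkoxide of 18 (chromium on O6) | C=C[C@@H](C)[C@@H](O[Si](C)(C)C(C)(C)C)[C@H]1OC(=O)C[C@@H]1[C@@H](O[Cr](Cl)Cl)/C=C(\C)CC=C | intermediate (not isolated)
18 | (4R,5S)-5-[(1R,2R)-1-{[tert-butyldimethylsilyl]oxy}-2-methylbut-3-en-1-yl]-4-[(1S,2E)-1-hydroxy-3-methylhexa-2,5-dien-1-yl]oxolan-2-one | C=C[C@@H](C)[C@@H](O[Si](C)(C)C(C)(C)C)[C@H]1OC(=O)C[C@@H]1[C@@H](O)/C=C(\C)CC=C | intermediate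
19 | (4R,5S)-5-[(1R,2R)-1-{[tert-butyldimethylsilyl]oxy}-2-methylbut-3-en-1-yl]-4-{(R)-hydroxy[(2R,3R)-3-methyl-3-(prop-2-en-1-yl)oxiran-2-yl]methyl}oxolan-2-one | C=C[C@@H](C)[C@@H](O[Si](C)(C)C(C)(C)C)[C@H]1OC(=O)C[C@@H]1[C@@H](O)[C@H]2O[C@]2(C)CC=C | intermediate
20 | (4S,5S)-5-[(1R,2R)-1-{[tert-butyldimethylsilyl]oxy}-2-methylbut-3-en-1-yl]-4-{(R)-[(2R,3R)-3-methyl-3-(prop-2-en-1-yl)oxiran-2-yl][(triethylsilyl)oxy]methyl}oxolan-2-one | C=C[C@@H](C)[C@@H](O[Si](C)(C)C(C)(C)C)[C@H]1OC(=O)C[C@@H]1[C@@H](O[Si](CC)(CC)CC)[C@H]2O[C@]2(C)CC=C | intermediate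
21 | (1Z;4R,5R,6R,7S,8S,9R,10R)-4,5-epoxy-4,10-dimethyl-6-(triethylsilyloxy)-9-(tert-butyldimethylsilyloxy)cyclodec-1-ene trans-fused at C7/C8 to a γ-lactone (C11H2; C12=O; O on C8) | O=C1O[C@@H]2[C@H](O[Si](C)(C)C(C)(C)C)[C@H](C)/C=C\C[C@@]3(C)O[C@@H]3[C@H](O[Si](CC)(CC)CC)[C@H]2C1 | intermediate
22 | (4R,5R,6R,7S,8S,9R,10R)-4,5-epoxy-4,10-dimethyl-6-(triethylsilyloxy)-9-(tert-butyldimethylsilyloxy)cyclodecane trans-fused at C7/C8 to a γ-lactone (C11H2; C12=O; O on C8) | O=C1O[C@@H]2[C@H](O[Si](C)(C)C(C)(C)C)[C@H](C)CCC[C@@]3(C)O[C@@H]3[C@H](O[Si](CC)(CC)CC)[C@H]2C1 | intermediate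
23 | lithium enolate of 22 (C11=C12–O−) | [Li+].[O-]C1O[C@@H]2[C@H](O[Si](C)(C)C(C)(C)C)[C@H](C)CCC[C@@]3(C)O[C@@H]3[C@H](O[Si](CC)(CC)CC)[C@H]2C=1 | intermediate (not isolated)
24 | 11-(dimethylaminomethyl) derivative of 22 (C11 configuration open) | CN(C)CC1C(=O)O[C@@H]2[C@H](O[Si](C)(C)C(C)(C)C)[C@H](C)CCC[C@@]3(C)O[C@@H]3[C@H](O[Si](CC)(CC)CC)[C@@H]12 | intermediate (not isolated)
25 | 11-(trimethylammoniomethyl) derivative of 22 as its iodide (C11 configuration open) | C[N+](C)(C)CC1C(=O)O[C@@H]2[C@H](O[Si](C)(C)C(C)(C)C)[C@H](C)CCC[C@@]3(C)O[C@@H]3[C@H](O[Si](CC)(CC)CC)[C@@H]12.[I-] | intermediate (not isolated)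
26 | (4R,5R,6R,7S,8S,9R,10R)-4,5-epoxy-4,10-dimethyl-6-(triethylsilyloxy)-9-(tert-butyldimethylsilyloxy)cyclodecane trans-fused at C7/C8 to an α-methylene γ-lactone (C11=C13H2; C12=O; O on C8) | C=C1C(=O)O[C@@H]2[C@H](O[Si](C)(C)C(C)(C)C)[C@H](C)CCC[C@@]3(C)O[C@@H]3[C@H](O[Si](CC)(CC)CC)[C@@H]12 | intermediate
27 | (4R,5R,6R,7R,8S,9R,10R)-4,5-epoxy-6-hydroxy-4,10-dimethyl-9-(tert-butyldimethylsilyloxy)cyclodecane trans-fused at C7/C8 to an α-methylene γ-lactone | C=C1C(=O)O[C@@H]2[C@H](O[Si](C)(C)C(C)(C)C)[C@H](C)CCC[C@@]3(C)O[C@@H]3[C@H](O)[C@@H]12 | intermediate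
28 | (4R,5R,6R,7R,8S,9R,10R)-4,5-epoxy-4,10-dimethyl-6-[(E)-2-methylbut-2-enoyloxy]-9-(tert-butyldimethylsilyloxy)cyclodecane trans-fused at C7/C8 to an α-methylene γ-lactone | C=C1C(=O)O[C@@H]2[C@H](O[Si](C)(C)C(C)(C)C)[C@H](C)CCC[C@@]3(C)O[C@@H]3[C@H](OC(=O)/C(C)=C/C)[C@@H]12 | intermediate
29 | (4R,5R,6R,7S,8S,9R,10R)-4,5-epoxy-9-hydroxy-4,10-dimethyl-6-[(E)-2-methylbut-2-enoyloxy]cyclodecane trans-fused at C7/C8 to an α-methylene γ-lactone (CNP0165329.2) | C=C1C(=O)O[C@@H]2[C@H](O)[C@H](C)CCC[C@@]3(C)O[C@@H]3[C@H](OC(=O)/C(C)=C/C)[C@@H]12 | target

## Step count and least certain steps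

Total: 17 steps. Longest linear sequence: 16 steps (steps 1–7 and 9–17, from 1); step 8 is a one-step side branch.

Step 12 (key step). The most likely failure is intermolecular metathesis winning over closure of a strained ten-membered ring, made worse by slow engagement of the branched, silyloxy-flanked C10 vinyl group. Migration of a terminal alkene before closure is the second risk. The fallback makes C1–C2 intermolecularly and closes the ring at C5–C6 instead. It sets out from 12 and 15.
- Cross-metathesis of the C10 vinyl group of 12 with the allyl group of 15 in excess (second-generation Grubbs catalyst, CH2Cl2, 40 °C) would give the (E)-iodo aldehyde F1.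
- Diimide made from KO2CN=NCO2K and acetic acid (a sulfonylhydrazide would condense with the aldehyde) would saturate C1=C2 to the saturated iodo aldehyde F2.
- An intramolecular Nozaki–Hiyama–Kishi reaction (CrCl2, NiCl2 cat., DMSO/THF, high dilution) would close the ring to the ten-membered allylic alcohol F3.
- Sharpless epoxidation as in step 10 would give the ten-membered epoxy alcohol F4, and silylation with TESCl and imidazole comes back to the route at 22.
- In this variant C6 is set on the ring and might need correction by oxidation and reduction.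

Step 9. The likely problems are poor facial selectivity at C6, because the two carbon substituents on C7 differ little in size, and epimerisation at C7 or β-elimination of the lactone oxygen if the coupling is slow. The fallback corrects C6 under reagent control. It sets out from 18, taken as the mixture with its C6 epimer F5. Dess–Martin oxidation of the mixture would give the enone F6. Corey–Bakshi–Shibata reduction with the (S)-2-methyl oxazaborolidine and catecholborane at −78 °C, the alkenyl group acting as the larger substituent, would return 18.

Step 10. The likely problems are erosion of the erythro preference and slow turnover, because the C4 methyl group cis to the carbinol raises allylic strain in the titanium-bound transition state, and titanium alkoxide-mediated migration of the lactone from O8 to O6. The fallback epoxidises under catalyst control without using the hydroxyl. It sets out from 18. Silylation (TESCl, imidazole) would give the triethylsilyl ether F7. Shi epoxidation with the D-fructose-derived ketone (Oxone, K2CO3 buffer, MeCN/dimethoxymethane/H2O, 0 °C) should take the trisubstituted alkene in preference to the terminal ones, on the face that gives (4R,5R), and comes back to the route at 20.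

Step 5. The likely problems are insufficient facial discrimination by the lactone stereocentres with an achiral boronate, and epimerisation at C8 during a slow uncatalysed addition. The fallback adds reagent control. It sets out from 6. The (S,S)-diisopropyl tartrate (E)-crotylboronate F8 (toluene, 4 Å MS, −78 °C) attacks the aldehyde face that the substrate already prefers, so the two influences reinforce each other. The tartrate borate ester F9 formed in the flask is hydrolysed on work-up, and the route is rejoined at 9.

## Further compounds

F1 | step 12 | (E)-cross-metathesis iodo aldehyde from 12 and 15 (C1=C2 E; C4=C5 E; vinyl iodide at C5) | I/C=C(\C)C/C=C/[C@@H](C)[C@@H](O[Si](C)(C)C(C)(C)C)[C@H]1OC(=O)C[C@@H]1C=O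
F2 | step 12 | saturated iodo aldehyde (C1–C2 single bond) | I/C=C(\C)CCC[C@@H](C)[C@@H](O[Si](C)(C)C(C)(C)C)[C@H]1OC(=O)C[C@@H]1C=O
F3 | step 12 | ten-membered (4E)-allylic alcohol: C6 hydroxyl; O9 tert-butyldimethylsilyl; trans-fused γ-lactone | O=C1O[C@@H]2[C@H](O[Si](C)(C)C(C)(C)C)[C@H](C)CCC/C(C)=C/[C@H](O)[C@H]2C1
F4 | step 12 | ten-membered 4,5-epoxy alcohol: C6 hydroxyl; O9 tert-butyldimethylsilyl; trans-fused γ-lactone | O=C1O[C@@H]2[C@H](O[Si](C)(C)C(C)(C)C)[C@H](C)CCC[C@@]3(C)O[C@@H]3[C@H](O)[C@H]2C1
F5 | step 9 | C6 epimer of 18 | C=C[C@@H](C)[C@@H](O[Si](C)(C)C(C)(C)C)[C@H]1OC(=O)C[C@@H]1[C@H](O)/C=C(\C)CC=C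
F6 | step 9 | C6 enone from 18 and F5 | C=C[C@@H](C)[C@@H](O[Si](C)(C)C(C)(C)C)[C@H]1OC(=O)C[C@@H]1C(=O)/C=C(\C)CC=C
F7 | step 10 | triethylsilyl ether of 18 | C=C[C@@H](C)[C@@H](O[Si](C)(C)C(C)(C)C)[C@H]1OC(=O)C[C@@H]1[C@@H](O[Si](CC)(CC)CC)/C=C(\C)CC=C
F8 | step 5 | diisopropyl (4S,5S)-2-[(2E)-but-2-en-1-yl]-1,3,2-dioxaborolane-4,5-dicarboxylate | C/C=C/CB1O[C@H](C(=O)OC(C)C)[C@@H](C(=O)OC(C)C)O1
F9 | step 5 | tartrate borate ester of 9 (boron on O9) | C=C[C@@H](C)[C@@H](OB2O[C@H](C(=O)OC(C)C)[C@@H](C(=O)OC(C)C)O2)[C@H]1OC(=O)C[C@@H]1C3OCCO3
A1 | alternative 1 | terpene-derived enone: 4-(tert-butyldimethylsilyloxy)-2-methyl-5-[2-(triethylsilyloxy)propan-2-yl]cyclohex-2-en-1-one | O=C1C(C)=C[C@H](O[Si](C)(C)C(C)(C)C)[C@@H](C(C)(C)O[Si](CC)(CC)CC)C1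
A2 | alternative 1 | 1-methylcyclobutene | CC1=CCC1
A3 | alternative 1 | cis-anti-cis tricyclic photoadduct | O=C1[C@@]2(C)[C@@H]3CC[C@]3(C)[C@H]2[C@H](O[Si](C)(C)C(C)(C)C)[C@@H](C(C)(C)O[Si](CC)(CC)CC)C1
A4 | alternative 1 | (1(10)E,4E)-cyclodeca-1(10),4-dien-9-one from cycloreversion of A3 | O=C1/C(C)=C/CC/C(C)=C/[C@H](O[Si](C)(C)C(C)(C)C)[C@@H](C(C)(C)O[Si](CC)(CC)CC)C1
A5 | alternative 2 | (1S,2R,6R)-2-[(E)-2-(4-methoxybenzyloxy)ethenyl]-2,6-dimethyl-1-[(E)-3-methylbuta-1,3-dien-1-yl]cyclohexan-1-ol | O[C@]1(/C=C/C(C)=C)[C@H](C)CCC[C@]1(C)/C=C/OCc2ccc(OC)cc2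
A6 | alternative 2 | (E)-cyclodecenone with C6 4-methoxybenzyloxy; C7 isopropenyl; C10 methyl | C1C(=O)[C@H](C)CCC/C(C)=C/[C@H](OCc2ccc(OC)cc2)[C@H]1C(C)=C
A7 | alternative 3 | thirteen-membered α-allyloxy ketone (geometry of the C7=C11 alkene left open) | O=C1COCC(C)=C[C@@H](O[Si](C)(C)C(C)(C)C)/C=C(\C)CCC[C@H]1C
A8 | alternative 3 | 8-hydroxy-9-oxo (E)-cyclodecene with C7 isopropenyl; O6 tert-butyldimethylsilyl | O[C@@H]1C(=O)[C@H](C)CCC/C(C)=C/[C@H](O[Si](C)(C)C(C)(C)C)[C@H]1C(C)=C
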